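**Retrosynthetic overview**

1. Target ⇒ acetylation and hydrogenolysis of the bis-benzyl 8-hydroxy furofuran; its bridgehead OH ⇒ enolate hydroxylation of a cis-fused furofuranone, where the cis ring fusion dictates the C8 configuration.
2. Furofuranone ⇒ C2-symmetric exo,exo-dilactone; the two aryl groups are identical, so either lactone may be taken down to the ether.
3. Dilactone ⇒ 2,3-bis[aryl(hydroxy)methyl]succinyl bis-imide by double lactonisation with loss of both auxiliaries.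
4. Bis-imide ⇒ two intermolecular Evans syn aldol additions of boron enolates to O-benzylvanillin (C7'–C8' first, C7–C8 second), starting from a pent-4-enoyl imide whose allyl group is later cleaved to the second acyl arm.
5. Ring order: rings A and B close together as γ-lactones; ring B is reduced to the ether first, ring A after the hydroxylation.

Assumption: lignan numbering is used (C7, C8, C9 = acetoxylated half; C7', C8', C9' = other half; ring A = O/C7'/C8'/C8/C9, ring B = O/C7/C8/C8'/C9'); Ar = 4-(benzyloxy)-3-methoxyphenyl; Xc = (4R)-4-benzyl-2-oxo-1,3-oxazolidin-3-yl; TBS = tert-butyldimethylsilyl; O-benzylvanillin and both enantiomers of 4-benzyl-1,3-oxazolidin-2-one are bought.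

**Route**

Step 1
Reactants: 1 (R)-4-benzyl-1,3-oxazolidin-2-one; 2 pent-4-enoyl chloride
Product: 3 (4R)-4-benzyl-3-(pent-4-enoyl)-1,3-oxazolidin-2-one
Conditions: Et3N, DMAP (cat.), CH2Cl2, 0 °C to rt
Reagents that add atoms: none
Why: DMAP-catalysed N-acylation of the oxazolidinone by the acid chloride; no stereocentre is involved.

Step 2
Reactants: 3 (4R)-4-benzyl-3-(pent-4-enoyl)-1,3-oxazolidin-2-one; 4 4-(benzyloxy)-3-methoxybenzaldehyde
Product: 6 (4R)-4-benzyl-3-[(2R)-2-[(R)-Ar(hydroxy)methyl]pent-4-enoyl]-1,3-oxazolidin-2-one, via Z-dibutylboron enolate 5 (not isolated)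
Conditions: n-Bu2BOTf, i-Pr2NEt, CH2Cl2, −78 to 0 °C; then 4, −78 to 0 °C; pH 7 phosphate buffer, MeOH, 30% H2O2, 0 °C
Reagents that add atoms: none
Why: Evans syn aldol; the Z-boron enolate reacts through a Zimmerman–Traxler chair on the face away from the auxiliary benzyl group, setting C8' and C7' as (2R,3R).

Step 3
Reactants: 6 syn aldol adduct
Product: 7 (4R)-4-benzyl-3-[(2R)-2-[(R)-Ar(TBSO)methyl]pent-4-enoyl]-1,3-oxazolidin-2-one
Conditions: TBSOTf, 2,6-lutidine, CH2Cl2, −78 to 0 °C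
Reagents that add atoms: tert-butyldimethylsilyl triflate, CC(C)(C)[Si](C)(C)OS(=O)(=O)C(F)(F)F
Why: Silylation of the secondary benzylic alcohol blocks retro-aldol and premature lactonisation in the steps that follow.

Step 4
Reactants: 7 silyl ether
Product: 8 (3R)-4-Xc-3-[(R)-Ar(TBSO)methyl]-4-oxobutanal
Conditions: OsO4 (2 mol%), NaIO4, 2,6-lutidine, dioxane/H2O 3:1, rt
Reagents that add atoms: OsO4, O=[Os](=O)(=O)=O; NaIO4, [Na+].[O-]I(=O)(=O)=O
Why: Lemieux–Johnson oxidative cleavage takes the terminal alkene to the aldehyde, and the electron-rich arenes, the imide and the silyl ether are inert to it.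

Step 5
Reactants: 8 aldehyde
Product: 9 (3R)-4-Xc-3-[(R)-Ar(TBSO)methyl]-4-oxobutanoic acid
Conditions: NaClO2, NaH2PO4, 2-methylbut-2-ene, t-BuOH/H2O, 0 °C to rt
Reagents that add atoms: sodium chlorite, [Na+].[O-]Cl=O
Why: Pinnick oxidation of the aldehyde to the acid; the alkene scavenger removes HOCl before it can chlorinate the arenes.

Step 6
Reactants: 9 acid; 1 (R)-4-benzyl-1,3-oxazolidin-2-one
Product: 11 (2R)-2-[(R)-Ar(TBSO)methyl]-1,4-bis(Xc)butane-1,4-dione, via mixed pivalic anhydride 10 (not isolated)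
Conditions: t-BuCOCl, Et3N, THF, −20 °C; then 1, LiCl, rt
Reagents that add atoms: none
Why: Mixed-anhydride N-acylation; the oxazolidinone attacks the unhindered carbonyl of the anhydride, and the existing imide and both stereocentres are untouched.

Step 7
Reactants: 11 bis-imide; 4 4-(benzyloxy)-3-methoxybenzaldehyde
Product: 13 (2R,3R)-2-[(R)-Ar(TBSO)methyl]-3-[(R)-Ar(hydroxy)methyl]-1,4-bis(Xc)butane-1,4-dione, via Z-dibutylboron enolate 12 (not isolated)
Conditions: n-Bu2BOTf, i-Pr2NEt, CH2Cl2, −78 to 0 °C; then 4, −78 to 0 °C; pH 7 phosphate buffer, MeOH, 30% H2O2, 0 °C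
Reagents that add atoms: none
Why: Second Evans syn aldol; only the unbranched CH2–C(=O)Xc arm is enolised (the α-branched imide is protected by A(1,3) strain), and the same (R)-auxiliary sets C8 and C7 with the same sense as step 2, giving the C2-symmetric backbone.

Step 8
Reactants: 13 aldol adduct
Product: 16 (3R,3aR,6R,6aR)-3,6-bis(Ar)tetrahydro-1H,3H-furo[3,4-c]furan-1,4-dione (C2-symmetric exo,exo-dilactone), via desilylated diol 14 (not isolated), via hydroxy lactone imide 15 (not isolated)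
Conditions: HF·pyridine, THF, 0 °C to rt; then Et3N, DMAP (cat.), CH2Cl2, rt
Reagents that add atoms: none
Why: Fluoride desilylation followed by two 5-exo lactonisations (intramolecular acyl transfer from the N-acyl oxazolidinones); no C–O bond at C7 or C7' is broken, so both aryl groups end up exo on the cis-fused bicycle.

Step 9
Reactants: 16 dilactone
Product: 17 (3R,3aR,6R,6aR)-4-hydroxy-3,6-bis(Ar)tetrahydro-1H,3H-furo[3,4-c]furan-1-one (mono-lactol; anomers at C4)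
Conditions: i-Bu2AlH (1.0 equiv), CH2Cl2, −78 °C; MeOH, aq. potassium sodium tartrate
Reagents that add atoms: none
Why: Partial hydride reduction of one of the two equivalent lactones stops at the aluminium hemiacetal at −78 °C; the outcome is statistical (roughly half mono-lactol at best), so unreacted 16 is recovered and recycled.

Step 10
Reactants: 17 mono-lactol
Product: 18 (3R,3aS,6R,6aR)-3,6-bis(Ar)tetrahydro-1H,3H-furo[3,4-c]furan-1-one (furofuranone; ring B now an ether)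
Conditions: Et3SiH, BF3·OEt2, CH2Cl2, −78 to −40 °C
Reagents that add atoms: none
Why: Ionic hydrogenation of the lactol through its oxocarbenium ion gives the CH2–O ether (no new stereocentre), and at low temperature the lactone and the benzylic C–O bonds are not ionised.

Step 11
Reactants: 18 furofuranone
Product: 20 (3R,3aS,6S,6aS)-6a-hydroxy-3,6-bis(Ar)tetrahydro-1H,3H-furo[3,4-c]furan-1-one, via potassium enolate 19 (not isolated)
Conditions: KN(SiMe3)2, THF, −78 °C; then 2-(phenylsulfonyl)-3-phenyloxaziridine, −78 °C; aq. NH4Cl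
Reagents that add atoms: 2-(phenylsulfonyl)-3-phenyloxaziridine (Davis oxaziridine), O=S(=O)(c1ccccc1)N1OC1c1ccccc1
Why: Davis enolate hydroxylation; the bridgehead enolate can only be oxidised on the convex face of the cis-fused bicycle, so OH replaces H at C8 with the target configuration, and loss of the ring B alkoxide is disfavoured because the C7–O bond lies near the enolate plane.

Step 12
Reactants: 20 hydroxy furofuranone
Product: 21 (3R,3aS,6S,6aS)-3,6-bis(Ar)tetrahydro-1H,3H-furo[3,4-c]furan-1,6a-diol (lactol at C9; anomers at C1)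
Conditions: i-Bu2AlH (2.5 equiv), CH2Cl2, −78 °C; aq. potassium sodium tartrate
Reagents that add atoms: none
Why: Hydride reduction of the remaining lactone to the lactol; the first equivalent is consumed by the tertiary hydroxyl and no stereocentre of the backbone is affected.

Step 13
Reactants: 21 lactol
Product: 22 (3S,3aR,6R,6aS)-3,6-bis(Ar)tetrahydro-1H,3H-furo[3,4-c]furan-3a(4H)-ol
Conditions: Et3SiH, BF3·OEt2, CH2Cl2, −78 to −20 °C
Reagents that add atoms: none
Why: Second ionic hydrogenation of a lactol via its oxocarbenium ion completes ring A as the ether; the tertiary alcohol cannot ionise at the bridgehead.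

Step 14
Reactants: 22 tertiary alcohol
Product: 23 [(3S,3aR,6R,6aS)-3,6-bis(Ar)tetrahydro-1H,3H-furo[3,4-c]furan-3a(4H)-yl] acetate
Conditions: Ac2O, DMAP, Et3N, CH2Cl2, rt to 40 °C
Reagents that add atoms: acetic anhydride, CC(=O)OC(C)=O
Why: DMAP-mediated acylation of the only free hydroxyl, which sits on the accessible convex face; both phenols are still benzylated.

Step 15
Reactants: 23 bis-benzyl acetate
Product: 24 [(3S,3aR,6R,6aS)-3,6-bis(4-hydroxy-3-methoxyphenyl)tetrahydro-1H,3H-furo[3,4-c]furan-3a(4H)-yl] acetate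
Conditions: H2 (1 atm), 10% Pd/C, EtOAc, rt, stopped at full conversion
Reagents that add atoms: none
Why: Hydrogenolysis of aryl benzyl ethers is much faster than cleavage of the ring benzylic C–O bonds in a neutral aprotic solvent, and the tertiary acetate is inert.

**Compound list**

1 | (R)-4-benzyl-1,3-oxazolidin-2-one | O=C1N[C@H](Cc2ccccc2)CO1 | starting material
2 | pent-4-enoyl chloride | C=CCCC(Cl)=O | starting material
3 | (4R)-4-benzyl-3-(pent-4-enoyl)-1,3-oxazolidin-2-one | C=CCCC(=O)N1C(=O)OC[C@H]1Cc1ccccc1 | intermediate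
4 | 4-(benzyloxy)-3-methoxybenzaldehyde (O-benzylvanillin) | COc1cc(C=O)ccc1OCc1ccccc1 | starting material
5 | Z-dibutylboron enolate of 3 | C=CC/C=C(\OB(CCCC)CCCC)N1C(=O)OC[C@H]1Cc1ccccc1 | intermediate (not isolated)
6 | (4R)-4-benzyl-3-[(2R)-2-[(R)-Ar(hydroxy)methyl]pent-4-enoyl]-1,3-oxazolidin-2-one | C=CC[C@@H](C(=O)N1C(=O)OC[C@H]1Cc1ccccc1)[C@@H](O)c1ccc(OCc2ccccc2)c(OC)c1 | intermediate
7 | TBS ether of 6 | C=CC[C@@H](C(=O)N1C(=O)OC[C@H]1Cc1ccccc1)[C@@H](O[Si](C)(C)C(C)(C)C)c1ccc(OCc2ccccc2)c(OC)c1 | intermediate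
8 | (3R)-4-Xc-3-[(R)-Ar(TBSO)methyl]-4-oxobutanal | O=CC[C@@H](C(=O)N1C(=O)OC[C@H]1Cc1ccccc1)[C@@H](O[Si](C)(C)C(C)(C)C)c1ccc(OCc2ccccc2)c(OC)c1 | intermediate
9 | (3R)-4-Xc-3-[(R)-Ar(TBSO)methyl]-4-oxobutanoic acid | OC(=O)C[C@@H](C(=O)N1C(=O)OC[C@H]1Cc1ccccc1)[C@@H](O[Si](C)(C)C(C)(C)C)c1ccc(OCc2ccccc2)c(OC)c1 | intermediate
10 | mixed anhydride of 9 with pivalic acid | CC(C)(C)C(=O)OC(=O)C[C@@H](C(=O)N1C(=O)OC[C@H]1Cc1ccccc1)[C@@H](O[Si](C)(C)C(C)(C)C)c1ccc(OCc2ccccc2)c(OC)c1 | intermediate (not isolated)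
11 | (2R)-2-[(R)-Ar(TBSO)methyl]-1,4-bis(Xc)butane-1,4-dione | O=C(C[C@@H](C(=O)N1C(=O)OC[C@H]1Cc1ccccc1)[C@@H](O[Si](C)(C)C(C)(C)C)c1ccc(OCc2ccccc2)c(OC)c1)N1C(=O)OC[C@H]1Cc1ccccc1 | intermediate
12 | Z-dibutylboron enolate of 11 (unbranched arm) | CCCCB(CCCC)O/C(N1C(=O)OC[C@H]1Cc1ccccc1)=C\[C@@H](C(=O)N1C(=O)OC[C@H]1Cc1ccccc1)[C@@H](O[Si](C)(C)C(C)(C)C)c1ccc(OCc2ccccc2)c(OC)c1 | intermediate (not isolated)
13 | (2R,3R)-2-[(R)-Ar(TBSO)methyl]-3-[(R)-Ar(hydroxy)methyl]-1,4-bis(Xc)butane-1,4-dione | O=C(N1C(=O)OC[C@H]1Cc1ccccc1)[C@@H]([C@@H](O)c1ccc(OCc2ccccc2)c(OC)c1)[C@@H](C(=O)N1C(=O)OC[C@H]1Cc1ccccc1)[C@@H](O[Si](C)(C)C(C)(C)C)c1ccc(OCc2ccccc2)c(OC)c1 | intermediate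
14 | (2R,3R)-2,3-bis[(R)-Ar(hydroxy)methyl]-1,4-bis(Xc)butane-1,4-dione | O=C(N1C(=O)OC[C@H]1Cc1ccccc1)[C@@H]([C@@H](O)c1ccc(OCc2ccccc2)c(OC)c1)[C@@H](C(=O)N1C(=O)OC[C@H]1Cc1ccccc1)[C@@H](O)c1ccc(OCc2ccccc2)c(OC)c1 | intermediate (not isolated)
15 | (3R,4R,5R)-5-Ar-4-(Xc-carbonyl)-3-[(R)-Ar(hydroxy)methyl]oxolan-2-one | O=C1O[C@@H](c2ccc(OCc3ccccc3)c(OC)c2)[C@H](C(=O)N2C(=O)OC[C@H]2Cc2ccccc2)[C@@H]1[C@@H](O)c1ccc(OCc2ccccc2)c(OC)c1 | intermediate (not isolated)
16 | (3R,3aR,6R,6aR)-3,6-bis(Ar)tetrahydro-1H,3H-furo[3,4-c]furan-1,4-dione | O=C1O[C@@H](c2ccc(OCc3ccccc3)c(OC)c2)[C@@H]2C(=O)O[C@@H](c3ccc(OCc4ccccc4)c(OC)c3)[C@H]12 | intermediate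
17 | (3R,3aR,6R,6aR)-4-hydroxy-3,6-bis(Ar)tetrahydro-1H,3H-furo[3,4-c]furan-1-one, anomeric mixture | O=C1O[C@@H](c2ccc(OCc3ccccc3)c(OC)c2)[C@@H]2C(O)O[C@@H](c3ccc(OCc4ccccc4)c(OC)c3)[C@H]12 | intermediate
18 | (3R,3aS,6R,6aR)-3,6-bis(Ar)tetrahydro-1H,3H-furo[3,4-c]furan-1-one | O=C1O[C@@H](c2ccc(OCc3ccccc3)c(OC)c2)[C@@H]2CO[C@@H](c3ccc(OCc4ccccc4)c(OC)c3)[C@H]12 | intermediate
19 | potassium enolate of 18 | [K+].[O-]C1=C2[C@H](c3ccc(OCc4ccccc4)c(OC)c3)OC[C@H]2[C@H](c2ccc(OCc3ccccc3)c(OC)c2)O1 | intermediate (not isolated)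
20 | (3R,3aS,6S,6aS)-6a-hydroxy-3,6-bis(Ar)tetrahydro-1H,3H-furo[3,4-c]furan-1-one | O=C1O[C@@H](c2ccc(OCc3ccccc3)c(OC)c2)[C@@H]2CO[C@@H](c3ccc(OCc4ccccc4)c(OC)c3)[C@]12O | intermediate
21 | (3R,3aS,6S,6aS)-3,6-bis(Ar)tetrahydro-1H,3H-furo[3,4-c]furan-1,6a-diol, anomeric mixture | OC1O[C@@H](c2ccc(OCc3ccccc3)c(OC)c2)[C@@H]2CO[C@@H](c3ccc(OCc4ccccc4)c(OC)c3)[C@]12O | intermediate
22 | (3S,3aR,6R,6aS)-3,6-bis(Ar)tetrahydro-1H,3H-furo[3,4-c]furan-3a(4H)-ol | C1O[C@@H](c2ccc(OCc3ccccc3)c(OC)c2)[C@@H]2CO[C@@H](c3ccc(OCc4ccccc4)c(OC)c3)[C@]12O | intermediate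
23 | [(3S,3aR,6R,6aS)-3,6-bis(Ar)tetrahydro-1H,3H-furo[3,4-c]furan-3a(4H)-yl] acetate | C1O[C@@H](c2ccc(OCc3ccccc3)c(OC)c2)[C@@H]2CO[C@@H](c3ccc(OCc4ccccc4)c(OC)c3)[C@]12OC(C)=O | intermediate
24 | [(3S,3aR,6R,6aS)-3,6-bis(4-hydroxy-3-methoxyphenyl)tetrahydro-1H,3H-furo[3,4-c]furan-3a(4H)-yl] acetate (7S,8R,7'R,8'S) | COc1cc([C@@H]2OC[C@@]3(OC(C)=O)[C@H](c4ccc(O)c(OC)c4)OC[C@@H]23)ccc1O | target

**Totals and risks**

Total step count: 15. Longest linear sequence: 15 steps (1 and 2 to 24; compounds 1 and 4 are each used twice).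

The three steps most likely to fail are steps 7, 11 and 13.

Step 7 may stall or lose selectivity. The enolate carries a very bulky α-substituent, and by the A(1,3)-strain model the resident C8' centre favours the opposite face to the one the auxiliary selects. The fallback makes the C7–C8 bond by auxiliary-controlled C-acylation followed by chelate-controlled reduction. It sets out from acid 9. Coupling as in step 6, but with (S)-4-benzyl-1,3-oxazolidin-2-one, gives the mixed bis-imide F1. Its chelated sodium Z-enolate (NaN(SiMe3)2, THF, −78 °C) takes carbon electrophiles on the face opposite to that used in the boron aldol, which is why the enantiomeric auxiliary is needed. Acylation with commercial 4-(benzyloxy)-3-methoxybenzoyl chloride gives the configurationally stable β-keto imide F2. Zn(BH4)2 reduces the ketone through the six-membered zinc chelate to the syn alcohol F3. F3 differs from 13 only in the configuration of one auxiliary and comes back to the route at dilactone 16 under the conditions of step 8.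

Step 11 may fail because the bridgehead potassium enolate can open ring B by β-alkoxide loss, or because the product alkoxide adds to the sulfonimine by-product. The fallback avoids a free enolate and sets out from furofuranone 18. LiN(i-Pr)2 in the presence of Me3SiCl (in situ quench, THF, −78 °C) gives the silyl ketene acetal F4. Rubottom oxidation with dimethyldioxirane (acetone, −40 °C) epoxidises it on the convex face, and silyl migration gives the α-silyloxy lactone F5. Aqueous citric acid work-up cleaves F5 and returns to the route at 20.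

Step 13 may fail because the oxocarbenium ion next to the C8 hydroxyl forms sluggishly, so the BF3·OEt2 needed may ionise the electron-rich benzylic ethers and epimerise C7 or C7'. The fallback closes ring A without a Lewis acid and sets out from hydroxy lactone 20. LiAlH4 (THF, 0 °C) gives the triol F6. TsCl in pyridine sulfonylates only the primary hydroxyl, giving the tosylate F7. Warming in pyridine, with no alkoxide present so that epoxide formation by the tertiary hydroxyl is suppressed, lets the C7' hydroxyl displace the tosylate in a 5-exo closure with retention at C7'. This returns to the route at 22; the epoxide remains the main hazard of this fallback.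

**Further compounds**

F1 | step 7 | (2R)-2-[(R)-Ar(TBSO)methyl]-1-[(4R)-4-benzyl-2-oxo-1,3-oxazolidin-3-yl]-4-[(4S)-4-benzyl-2-oxo-1,3-oxazolidin-3-yl]butane-1,4-dione | O=C(C[C@@H](C(=O)N1C(=O)OC[C@H]1Cc1ccccc1)[C@@H](O[Si](C)(C)C(C)(C)C)c1ccc(OCc2ccccc2)c(OC)c1)N1C(=O)OC[C@@H]1Cc1ccccc1
F2 | step 7 | (2R,3R)-2-[(R)-Ar(TBSO)methyl]-3-[4-(benzyloxy)-3-methoxybenzoyl]-1-[(4R)-4-benzyl-2-oxo-1,3-oxazolidin-3-yl]-4-[(4S)-4-benzyl-2-oxo-1,3-oxazolidin-3-yl]butane-1,4-dione | O=C(N1C(=O)OC[C@@H]1Cc1ccccc1)[C@@H](C(=O)c1ccc(OCc2ccccc2)c(OC)c1)[C@@H](C(=O)N1C(=O)OC[C@H]1Cc1ccccc1)[C@@H](O[Si](C)(C)C(C)(C)C)c1ccc(OCc2ccccc2)c(OC)c1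
F3 | step 7 | (2R,3R)-2-[(R)-Ar(TBSO)methyl]-3-[(R)-Ar(hydroxy)methyl]-1-[(4R)-4-benzyl-2-oxo-1,3-oxazolidin-3-yl]-4-[(4S)-4-benzyl-2-oxo-1,3-oxazolidin-3-yl]butane-1,4-dione | O=C(N1C(=O)OC[C@@H]1Cc1ccccc1)[C@@H]([C@@H](O)c1ccc(OCc2ccccc2)c(OC)c1)[C@@H](C(=O)N1C(=O)OC[C@H]1Cc1ccccc1)[C@@H](O[Si](C)(C)C(C)(C)C)c1ccc(OCc2ccccc2)c(OC)c1
F4 | step 11 | trimethylsilyl ketene acetal of 18 | C[Si](C)(C)OC1=C2[C@H](c3ccc(OCc4ccccc4)c(OC)c3)OC[C@H]2[C@H](c2ccc(OCc3ccccc3)c(OC)c2)O1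
F5 | step 11 | trimethylsilyl ether of 20 (6a-silyloxy furofuranone) | O=C1O[C@@H](c2ccc(OCc3ccccc3)c(OC)c2)[C@@H]2CO[C@@H](c3ccc(OCc4ccccc4)c(OC)c3)[C@]12O[Si](C)(C)C
F6 | step 13 | (2S,3R,4S)-2-Ar-3-(hydroxymethyl)-4-[(R)-Ar(hydroxy)methyl]oxolan-3-ol | OC[C@@]1(O)[C@H](c2ccc(OCc3ccccc3)c(OC)c2)OC[C@H]1[C@@H](O)c1ccc(OCc2ccccc2)c(OC)c1
F7 | step 13 | primary p-toluenesulfonate of F6 | Cc1ccc(S(=O)(=O)OC[C@@]2(O)[C@H](c3ccc(OCc4ccccc4)c(OC)c3)OC[C@H]2[C@@H](O)c2ccc(OCc3ccccc3)c(OC)c2)cc1
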